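**Plan**
- Retrosynthesis, first cut: the aryl–C7' bond of the syringylmethyl arm on C4 (C7' = benzylic carbon of that arm). It becomes an aryl Grignard addition to a C4 formyl group, the carbinol oxygen leaving later by hydrogenolysis; the formyl carbon is the inner carbon of a vinyl group.
- Second cut: O1–C2 and C3–C4 of the lactone. O1, C5, C4 and the vinyl arm come from vinylethylene carbonate; C2, C3 and the guaiacylmethyl arm come from a ketene made from O-benzyl dihydroferulic acid chloride.
- Enabling feature: in the ring O1–C2(=O)–C3–C4–C5, C5 is an unsubstituted OCH2 and C4 carries a one-carbon arm, so O1–C5–C4 maps onto an alkoxide/π-allyl dipole and C2–C3 onto the C=C=O unit of a ketene.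
- Forward order: ferulic acid to the acid chloride (3 steps); Pd (3+2) annulation closes the lactone, the only ring built; vinyl to CHO; aryl addition; one hydrogenolysis removes the carbinol oxygen and both benzyl ethers.
- Stereochemistry: C4 from the chiral ligand on palladium (dynamic kinetic use of the racemic carbonate); C3 trans to C4 by thermodynamic control at the enolisable α-carbon; the C7' carbinol centre is temporary.

Key step: step 4

Assumption: the sense of induction of the palladium ligand with this nucleophile cannot be predicted with confidence; the route is written with the (S,S,S)-phosphoramidite, and the (R,R,R)-antipode is used instead if the first run delivers the 4S series.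

**Route**

Step 1
Reactants: 1 ferulic acid
Product: 2 3-(4-hydroxy-3-methoxyphenyl)propanoic acid
Conditions: H2 (1 atm), 10% Pd/C, MeOH, rt
Reagents that add atoms: none
Why: Catalytic hydrogenation of the conjugated alkene of a cinnamic acid over palladium is routine and leaves the arene, phenol and acid untouched, with no stereocentre formed.

Step 2
Reactants: 2 3-(4-hydroxy-3-methoxyphenyl)propanoic acid
Product: 3 3-(4-benzyloxy-3-methoxyphenyl)propanoic acid
Conditions: BnBr (1.1 equiv), NaOH (2.5 equiv), EtOH–H2O, reflux; then HCl to pH 2
Reagents that add atoms: benzyl bromide, BrCc1ccccc1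
Why: Williamson ether synthesis on the dianion, in which the phenoxide is far more nucleophilic than the carboxylate and any benzyl ester that does form is saponified in the same alkaline medium before acidification.

Step 3
Reactants: 3 3-(4-benzyloxy-3-methoxyphenyl)propanoic acid
Product: 4 3-(4-benzyloxy-3-methoxyphenyl)propanoyl chloride
Conditions: (COCl)2, DMF (cat.), CH2Cl2, 0 °C to rt; evaporate, use crude
Reagents that add atoms: oxalyl chloride, ClC(=O)C(=O)Cl
Why: Standard acid chloride formation with oxalyl chloride and catalytic DMF gives only gaseous by-products and involves no Lewis acid that could trigger indanone formation, so the benzyl ether survives and the crude chloride can be used directly.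

Step 4
Reactants: 4 3-(4-benzyloxy-3-methoxyphenyl)propanoyl chloride; 5 4-vinyl-1,3-dioxolan-2-one (racemic)
Product: 8 (3R,4R)-3-(4-benzyloxy-3-methoxybenzyl)-4-vinyldihydrofuran-2(3H)-one, via (4-benzyloxy-3-methoxybenzyl)ketene 6 (not isolated), via cis-(3S,4R) lactone epimer 7 (not isolated)
Conditions: 4, polystyrene-bound BEMP, THF, −78 °C; cold filtrate added over 2 h to 5 (1.5 equiv), Pd2(dba)3·CHCl3 (2.5 mol %), (S,S,S)-BINOL bis(1-phenylethyl)amine phosphoramidite (10 mol %), THF, 0 °C to rt; then DBU (0.2 equiv), rt
Reagents that add atoms: none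
Why: Proposed new method: Pd(0) ionises racemic 5 with loss of CO2 to a π-allylpalladium alkoxide, the alkoxide adds to the carbonyl carbon of ketene 6 (O1–C2), and the resulting ester enolate, held two atoms from oxygen, alkylates the oxygen-proximal allyl terminus (C3–C4). The closest known reaction types are the Pd-catalysed decarboxylative (3+2) annulations of vinylethylene carbonates with isocyanates, aldehydes and Michael acceptors, the trapping of Pd allyl zwitterions by disubstituted ketenes in (4+2) and (5+2) modes, and the Ir/carbene (3+2) annulation of the same carbonate with enals; new here is a monosubstituted ketene closing to the five-membered lactone. The lactone closes 5-exo at the internal allyl carbon with the vinyl group left exocyclic, whereas the seven-membered 7-endo alternative needs the anti allyl complex and is the mode seen when five-ring closure would join two fully substituted carbons, which is not the case with the tertiary C3 and C4 formed here. C4 is set by the chiral ligand, because the diastereomeric allyl complexes from both enantiomers of 5 interconvert by π–σ–π shifts at the unsubstituted terminus faster than the ring closes; C3 is set relative to C4, since DBU enolises only C3 and carries any cis epimer 7 over to the more stable trans lactone 8. The step needs capture of an undimerised ketene by oxygen and an enolate that is not protonated before it cyclises, which the cold salt-free ketene stream (HCl stays on the resin, no ammonium salt present), its slow addition and the N–H-free ligand are meant to secure.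

Step 5
Reactants: 8 (3R,4R)-3-(4-benzyloxy-3-methoxybenzyl)-4-vinyldihydrofuran-2(3H)-one
Product: 9 (3R,4R)-4-(4-benzyloxy-3-methoxybenzyl)-5-oxotetrahydrofuran-3-carbaldehyde
Conditions: OsO4 (2 mol %), NaIO4 (4 equiv), 2,6-lutidine (2 equiv), dioxane–H2O 3:1, rt; dry azeotropically (toluene), use at once
Reagents that add atoms: sodium periodate, [Na+].[O-]I(=O)(=O)=O (terminal oxygen source); osmium tetroxide, O=[Os](=O)(=O)=O (catalytic oxygen carrier)
Why: Lemieux–Johnson oxidation of a terminal alkene under 2,6-lutidine buffering is reliable, 5-oxotetrahydrofuran-3-carbaldehydes are an isolable compound class, and enolisation at C4 is self-correcting because C3 stays fixed and the trans arrangement is the stable one.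

Step 6
Reactants: 10 4-bromo-2,6-dimethoxyphenol
Product: 11 2-(benzyloxy)-5-bromo-1,3-dimethoxybenzene
Conditions: BnBr (1.2 equiv), K2CO3, DMF, 60 °C
Reagents that add atoms: benzyl bromide, BrCc1ccccc1
Why: Williamson ether synthesis of an acidic, moderately hindered phenol with benzyl bromide and carbonate in DMF, in which the bromine fixes the ring position that will later be joined to C7'.

Step 7
Reactants: 9 (3R,4R)-4-(4-benzyloxy-3-methoxybenzyl)-5-oxotetrahydrofuran-3-carbaldehyde; 11 2-(benzyloxy)-5-bromo-1,3-dimethoxybenzene
Product: 13 (3R,4R)-3-(4-benzyloxy-3-methoxybenzyl)-4-[(4-benzyloxy-3,5-dimethoxyphenyl)(hydroxy)methyl]dihydrofuran-2(3H)-one (both C7' epimers), via (4-benzyloxy-3,5-dimethoxyphenyl)magnesium bromide 12 (not isolated)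
Conditions: 11, Mg turnings, LiCl, THF, rt; 12 (1.2 equiv) added to 9, THF, −78 °C; sat. aq NH4Cl at −78 °C
Reagents that add atoms: none
Why: Magnesium insertion into an electron-rich aryl bromide of the trialkoxyphenyl type followed by Grignard addition to an aldehyde, which at −78 °C with the aldehyde kept in excess should outrun both enolisation and attack on the lactone carbonyl, the new carbinol centre forming without control because it is removed in step 8.

Step 8
Reactants: 13 (3R,4R)-3-(4-benzyloxy-3-methoxybenzyl)-4-[(4-benzyloxy-3,5-dimethoxyphenyl)(hydroxy)methyl]dihydrofuran-2(3H)-one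
Product: 15 (3R,4R)-3-(4-hydroxy-3-methoxybenzyl)-4-(4-hydroxy-3,5-dimethoxybenzyl)dihydrofuran-2(3H)-one (the target), via debenzylated 7'-carbinol 14 (not isolated)
Conditions: H2 (3 atm), 10% Pd/C, EtOH, 50 °C
Reagents that add atoms: none
Why: Palladium-catalysed hydrogenolysis cleaves both aryl benzyl ethers and then the benzylic C7'–OH bond, which in 14 lies para to a free phenol and should be lost as is known for 7'-hydroxy dibenzylbutyrolactone lignans, while the neutral medium avoids acid-triggered cyclisation to an aryltetralin and leaves C3 and C4 untouched.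

**Compound list**

1 | ferulic acid | COc1cc(/C=C/C(=O)O)ccc1O | starting material
2 | 3-(4-hydroxy-3-methoxyphenyl)propanoic acid | COc1cc(CCC(=O)O)ccc1O | intermediate
3 | 3-(4-benzyloxy-3-methoxyphenyl)propanoic acid | COc1cc(CCC(=O)O)ccc1OCc1ccccc1 | intermediate
4 | 3-(4-benzyloxy-3-methoxyphenyl)propanoyl chloride | COc1cc(CCC(=O)Cl)ccc1OCc1ccccc1 | intermediate
5 | 4-vinyl-1,3-dioxolan-2-one (racemic) | C=CC1COC(=O)O1 | starting material
6 | (4-benzyloxy-3-methoxybenzyl)ketene, 3-(4-benzyloxy-3-methoxyphenyl)prop-1-en-1-one | COc1cc(CC=C=O)ccc1OCc1ccccc1 | intermediate (not isolated)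
7 | (3S,4R)-3-(4-benzyloxy-3-methoxybenzyl)-4-vinyldihydrofuran-2(3H)-one (cis C3 epimer, to the extent it forms) | COc1cc(C[C@@H]2C(=O)OC[C@@H]2C=C)ccc1OCc1ccccc1 | intermediate (not isolated)
8 | (3R,4R)-3-(4-benzyloxy-3-methoxybenzyl)-4-vinyldihydrofuran-2(3H)-one | COc1cc(C[C@H]2C(=O)OC[C@@H]2C=C)ccc1OCc1ccccc1 | intermediate
9 | (3R,4R)-4-(4-benzyloxy-3-methoxybenzyl)-5-oxotetrahydrofuran-3-carbaldehyde | COc1cc(C[C@H]2C(=O)OC[C@@H]2C=O)ccc1OCc1ccccc1 | intermediate
10 | 4-bromo-2,6-dimethoxyphenol | COc1cc(Br)cc(OC)c1O | starting material
11 | 2-(benzyloxy)-5-bromo-1,3-dimethoxybenzene | COc1cc(Br)cc(OC)c1OCc1ccccc1 | intermediate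
12 | (4-benzyloxy-3,5-dimethoxyphenyl)magnesium bromide | COc1cc([Mg]Br)cc(OC)c1OCc1ccccc1 | intermediate (not isolated)
13 | (3R,4R)-3-(4-benzyloxy-3-methoxybenzyl)-4-[(4-benzyloxy-3,5-dimethoxyphenyl)(hydroxy)methyl]dihydrofuran-2(3H)-one, C7' epimer mixture | COc1cc(C[C@H]2C(=O)OC[C@@H]2C(O)c2cc(OC)c(OCc3ccccc3)c(OC)c2)ccc1OCc1ccccc1 | intermediate
14 | (3R,4R)-3-(4-hydroxy-3-methoxybenzyl)-4-[hydroxy(4-hydroxy-3,5-dimethoxyphenyl)methyl]dihydrofuran-2(3H)-one, C7' epimer mixture | COc1cc(C[C@H]2C(=O)OC[C@@H]2C(O)c2cc(OC)c(O)c(OC)c2)ccc1O | intermediate (not isolated)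
15 | (3R,4R)-3-(4-hydroxy-3-methoxybenzyl)-4-(4-hydroxy-3,5-dimethoxybenzyl)dihydrofuran-2(3H)-one | COc1cc(C[C@H]2C(=O)OC[C@@H]2Cc2cc(OC)c(O)c(OC)c2)ccc1O | target

**Step count**

Total steps: 8. Longest linear sequence: 7 (steps 1, 2, 3, 4, 5, 7, 8); step 6 is a one-step branch.

**Steps most likely to fail**

Step 4 (proposed new method). The ketene may dimerise or oligomerise before the palladium alkoxide captures it. The tethered enolate may be protonated instead of cyclising, or may close at the far allyl terminus to a seven-membered lactone. The ligand may also give poor facial selectivity at C4. The fallback uses a known reaction type, the cooperative iridium/N-heterocyclic carbene (3+2) annulation of vinylethylene carbonate with enals, which forms the same two bonds. It sets out from 5, which is combined with (E)-3-(4-benzyloxy-3-methoxyphenyl)acrylaldehyde F1. F1 is an isomer of ketene 6 and is made in one Wittig step from commercial 4-benzyloxy-3-methoxybenzaldehyde and formylmethylenetriphenylphosphorane. The catalysts are [Ir(cod)Cl]2 with a chiral phosphoramidite–olefin ligand and a chiral triazolium carbene precursor with an amine base. The carbene converts the enal into an azolium enolate that attacks the substituted terminus of the iridium allyl (C3–C4), and the alkoxide then displaces the carbene (O1–C2). The catalyst pair is chosen for the (3R,4R) series, and the fallback comes back to the route at 8.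

Step 7. The basic Grignard reagent may enolise the formyl lactone, causing epimerisation at C4 or β-elimination with opening of the lactone, or it may add to the lactone carbonyl. The fallback replaces the organomagnesium addition by a neutral Nozaki–Hiyama–Kishi coupling. It sets out from 11, which is converted by copper-catalysed halogen exchange (CuI, N,N'-dimethylethylenediamine, NaI, dioxane, 110 °C) into 2-(benzyloxy)-5-iodo-1,3-dimethoxybenzene F2. F2 is then coupled with 9 using CrCl2 and catalytic NiCl2 in DMF at rt, and the fallback comes back to the route at 13.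

Step 5. The formyl lactone may not survive its own formation in the aqueous buffered medium, through ring-opening elimination across C4–C5, hydration or over-oxidation. The fallback moves the C4 arm to the acid oxidation level, which does not suffer from these processes, and bypasses both 9 and step 7.
- It sets out from 8, which is cleaved with catalytic OsO4 and Oxone in DMF to (3R,4R)-4-(4-benzyloxy-3-methoxybenzyl)-5-oxotetrahydrofuran-3-carboxylic acid F3.
- Oxalyl chloride with catalytic DMF gives (3R,4R)-4-(4-benzyloxy-3-methoxybenzyl)-5-oxotetrahydrofuran-3-carbonyl chloride F4.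
- Grignard reagent 12 is transmetalated with ZnCl2 to (4-benzyloxy-3,5-dimethoxyphenyl)zinc chloride F5, which is acylated by F4 under Pd(PPh3)4 in THF at rt (Negishi acylation, inert towards the lactone). This gives (3R,4R)-3-(4-benzyloxy-3-methoxybenzyl)-4-(4-benzyloxy-3,5-dimethoxybenzoyl)dihydrofuran-2(3H)-one F6.
- NaBH4 in MeOH–THF at 0 °C reduces the aryl ketone only, and the fallback comes back to the route at 13.

**Further compounds**

F1 | step 4 | (E)-3-(4-benzyloxy-3-methoxyphenyl)acrylaldehyde | COc1cc(/C=C/C=O)ccc1OCc1ccccc1
F2 | step 7 | 2-(benzyloxy)-5-iodo-1,3-dimethoxybenzene | COc1cc(I)cc(OC)c1OCc1ccccc1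
F3 | step 5 | (3R,4R)-4-(4-benzyloxy-3-methoxybenzyl)-5-oxotetrahydrofuran-3-carboxylic acid | COc1cc(C[C@H]2C(=O)OC[C@@H]2C(=O)O)ccc1OCc1ccccc1
F4 | step 5 | (3R,4R)-4-(4-benzyloxy-3-methoxybenzyl)-5-oxotetrahydrofuran-3-carbonyl chloride | COc1cc(C[C@H]2C(=O)OC[C@@H]2C(=O)Cl)ccc1OCc1ccccc1
F5 | step 5 | (4-benzyloxy-3,5-dimethoxyphenyl)zinc chloride | COc1cc([Zn]Cl)cc(OC)c1OCc1ccccc1
F6 | step 5 | (3R,4R)-3-(4-benzyloxy-3-methoxybenzyl)-4-(4-benzyloxy-3,5-dimethoxybenzoyl)dihydrofuran-2(3H)-one | COc1cc(C[C@H]2C(=O)OC[C@@H]2C(=O)c2cc(OC)c(OCc3ccccc3)c(OC)c2)ccc1OCc1ccccc1
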